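(The constants were chosen freely; the flask was simulated.)

The leftover of D is what I want from this flask, since the D that is gone has become D.L in one form or the other, and y is the rest of the charge.

D 25 mM; L 2.00 equiv; X 1.9 mol%; time 30 min

- amount of D.L and Q together at 30 min, in percent of the D charged
- concentration of D.L in solution at 30 min, in percent of saturation

    Q ⇌ D.L, rate k1*(cs1 - [D.L]) while solid is left; crystals form when [D.L] > cs1 (cs1 = 0.35 mM, k1 = 0.022 s⁻¹)
    D + L + X → D.L + X, rate k2*[D]*[L]*[X]/(1 + ([D]/sat2)) (sat2 = 0.058 M, k2 = 83 L² mol⁻² s⁻¹)

- for D.L the Q are counted in
- as a solid, counted per litre of solution: Q
- run time (flask): 30 min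

In the second step X comes out as it went in, so [X] stays at 0.475 mM, and each D takes one L, so [L] − [D] stays at its starting 25.0 mM. Leaving the crowding term aside, the logarithm of ρ = [L]/[D] climbs in a straight line, and what it gains is my log clock θ = 1.77, the rate constant times [X] times that difference times the time. In powers of ten, ρ starts at 0.301 and gains 0.769, so it ends near 11.8; ρ less one is the difference over [D], which leaves 9.27 % of the D.

The second way holds [L] at its charge of 50.0 mM and treats D as pseudo-first-order, so [D] falls by 1.54 powers of ten, a leftover of 2.88 %. The two part, and the second is the cheat: it keeps [L] at its charge while the flask's [L] sinks towards the lower 25.0 mM. The clock has a cheat of its own: the crowding term, which it leaves aside, divides the starting rate by 1.43; carrying that term through the integral, with the leftover above put into the correction, I commit to y = 88.0 %. My reckoning stops there and does not reach sat.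

The forecast says y = 87.8 % and sat = 144 %, holding that “dissolved D.L stays about 0.15 mM above the 0.35 mM solubility”.

The simulation gives y = 87.8 % and sat = 144 %, so the forecast stands, with 12.2 % of the D and 56.1 % of the L still unbound at 30.0 min.

This flask is unfinished at 30 min: y stands at 87.8 %, reaches 95.7 % in the run with L held unconsumed, and 100 % in ten times the time, so part of the gap comes from the consumption of L, acting together with the time given, both of which θ = 1.77 counts. The neighbour flask with 0.47 mol% of X has a clock of 0.439, which with the same correction gives y near 45.8 %; the computed value is 44.0 %.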